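I started the quick reckoning from 0.0126 h⁻¹, the fraction of the charge that dissolves per hour into a solution free of starting material.

| setting | alder | elm | maple | larch |
|---|---|---|---|---|
| solid substrate | 0.10 M | 0.10 M | 0.10 M | 0.10 M |
| temperature | 80 °C | −10 °C | 50 °C | 20 °C |
| time | 30 h | 30 h | 30 h | 30 h |

    starting material → target, rate k1*[starting material]/(1 + ([starting material]/sat1)) (sat1 = 0.051 M, k1 = 0.15 h⁻¹, Ea1 = 99.0 kJ mol⁻¹)
    target → over-reaction product (k2 = 1.7 × 10⁻⁴ h⁻¹, Ea2 = 117 kJ mol⁻¹)
    crystals ⇌ target, rate k3*(cs3 - [target]) while solid is left; crystals form when [target] > cs3 (cs3 = 0.084 M, k3 = 1.7 h⁻¹)
    solid substrate ⇌ starting material, rate k4*(cs4 - [starting material]) while solid is left; crystals form when [starting material] > cs4 (cs4 = 18 mM, k4 = 0.070 h⁻¹)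
    (constants at 20 °C)

- what is said of target includes crystals
- crystals, solid substrate is a solid; its amount is given per volume of the solution
- the list of constants is for 20 °C, to be carried to other temperatures by the activation energies
- at the start none of the solid substrate is in solution
- what has only dissolved of solid substrate counts as not reacted

- the flask with the highest amount of target, in percent of the solid substrate charged ("all alike" if they lie within 1.5 percentage points) (alder / elm / maple / larch / all alike)
- final target, as a percentage of the solid substrate charged, in alder
- final target, as a percentage of the solid substrate charged, in elm
- final target, as a percentage of the solid substrate charged, in maple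
- final target, as a percentage of the solid substrate charged, in larch

**The supply.** Dissolving has no activation energy on the list, so I took this supply as the same at each temperature. The first step's constant was 6.51 h⁻¹ in maple, far above the dissolution coefficient 0.070 h⁻¹, and larger still in alder, at 149 h⁻¹. So I let dissolving be the rate-limiting step in those two flasks. In elm the first step's 0.00146 h⁻¹ lay far below that coefficient, so I gave no number for elm, nor for larch.

**The ceiling.** Target, as a fraction p of the charge, gains the supply and loses p times the over-reaction constant, a plain first-order lag. The converted fraction x gains the supply as well. Dividing one rate by the other removed time: p = C(1 − exp(−x/C)). Here C is the ceiling, the supply over the over-reaction constant at that temperature, 86.0% in maple.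

**Two flasks.** Alder's over-reaction constant of 0.592 h⁻¹ gave a time constant of 1.69 h, far shorter than 30 h, so I put alder at its ceiling, 2.13%. Maple's time constant was 68.3 h, longer than the run. Its conversion of 37.8% gave 30.6%. I bet on maple, whose figure stood above alder's ceiling.

**The forecast.** It named maple, with 2.1% in alder, 0.37% in elm, 30.3% in maple and 20.5% in larch, holding that above room temperature “the supply limits the target”. My maple stood 0.30 percentage points above its figure.

**The result.** The simulation gave 2.13% in alder, 0.369% in elm, 30.1% in maple and 20.8% in larch, so maple came out highest.

**Thinner charge.** Alder stood at its ceiling of 2.13%. Maple's converted fraction as read, 37.2%, put the rule at 30.2%. The neighbour was maple with 0.040 M of solid substrate, time and all else held. The same dissolving was then a larger fraction of the charge, so the ceiling of 86.0% became 215%, beyond the charge itself, and the conversion became 94.5%. The rule gave 76.5%. That flask read 75.3%, with 7.0% of its charge unreacted.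

(All constants were set for the occasion; no experiment stands behind them.)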